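**Assumption:** the target has no stereocentre, so no enantiocontrol is needed; the one transient stereocentre (in 3) is carried as the racemate and erased in step 2.

**Retrosynthetic overview**
1. Target 9 ⇒ aldehyde 8 by reduction of C=O (last step).
2. 8 ⇒ vanillin 5 by three electrophilic brominations (C5 and C6 of vanillin first, then C2).
3. Vanillin 5 ⇒ mandelic acid 3 by oxidative decarboxylation.
4. 3 ⇒ guaiacol 1 + glyoxylic acid 2: aldol-type addition of the phenolate (through its para carbon) to the aldehyde carbonyl, the only C–C bond made.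
5. No ring is built; the benzene ring is bought in guaiacol.

**Route**

Step 1
Reactants: 1 guaiacol (2-methoxyphenol, 1.5 equiv); 2 glyoxylic acid (50 % aqueous solution, 1.0 equiv)
Product: 3 (±)-4-hydroxy-3-methoxymandelic acid
Conditions: NaOH (aq.), H2O, 0 °C → rt, 24 h; then HCl to pH 1–2, EtOAc extraction (excess 1 removed with toluene at pH 6 first)
Reagents that add atoms: none
Why: Aldol-type hydroxyalkylation in which sodium guaiacolate reacts as an aromatic enolate through the carbon para to O⁻ with the glyoxylate aldehyde; excess guaiacol suppresses double addition, and the new carbinol centre forms racemic and is removed in step 2.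

Step 2
Reactants: 3 (±)-4-hydroxy-3-methoxymandelic acid
Product: 5 vanillin (4-hydroxy-3-methoxybenzaldehyde), via 4-hydroxy-3-methoxyphenylglyoxylic acid 4 (not isolated)
Conditions: air (O2), CuSO4 (cat.), NaOH (aq.), 90–95 °C; then H2SO4 to pH 3–4, 60–80 °C
Reagents that add atoms: none
Why: Oxidative decarboxylation: Cu(II)-catalysed aerobic oxidation of the electron-rich benzylic carbinol gives the α-keto acid, which loses CO2 on acidification with assistance from the para-hydroxyl.

Step 3
Reactants: 5 vanillin
Product: 7 5,6-dibromovanillin (2,3-dibromo-4-hydroxy-5-methoxybenzaldehyde), via 5-bromovanillin 6 (not isolated)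
Conditions: Br2 (2.2 equiv), Fe powder (cat.), NaOAc (2.2 equiv), AcOH, rt, 6–12 h; aq. NaHSO3 quench
Reagents that add atoms: bromine, BrBr
Why: Electrophilic aromatic bromination in which the first bromine enters ortho to OH (C5) and the second, under FeBr3 catalysis, para to OMe (C6); acetate buffers the HBr.

Step 4
Reactants: 7 5,6-dibromovanillin
Product: 8 2,3,6-tribromo-4-hydroxy-5-methoxybenzaldehyde
Conditions: Br2 (1.5–2 equiv), Fe powder (cat.), anhydrous AcOH, 60–70 °C; aq. NaHSO3 quench
Reagents that add atoms: bromine, BrBr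
Why: FeBr3-catalysed electrophilic aromatic bromination at the only remaining C–H, which is ortho to OMe and para to a bromine; anhydrous acetic acid disfavours ipso-bromodeformylation at the carbon para to OH.

Step 5
Reactants: 8 2,3,6-tribromo-4-hydroxy-5-methoxybenzaldehyde
Product: 9 2,3,6-tribromo-4-hydroxy-5-methoxybenzyl alcohol (target)
Conditions: NaBH4 (2 equiv), THF/H2O 4:1, 0 °C → rt; then pH 6 phosphate buffer, EtOAc extraction
Reagents that add atoms: none
Why: Chemoselective borohydride reduction of the aldehyde leaves the aryl bromides and methyl ether untouched; a methanol-free, near-neutral work-up avoids quinone-methide etherification of the p-hydroxybenzyl alcohol.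

**Compound list**
1 | guaiacol (2-methoxyphenol) | COc1ccccc1O | starting material
2 | glyoxylic acid | O=CC(=O)O | starting material
3 | (±)-4-hydroxy-3-methoxymandelic acid [2-hydroxy-2-(4-hydroxy-3-methoxyphenyl)acetic acid, racemic] | COc1cc(C(O)C(=O)O)ccc1O | intermediate
4 | 4-hydroxy-3-methoxyphenylglyoxylic acid | COc1cc(C(=O)C(=O)O)ccc1O | intermediate
5 | vanillin (4-hydroxy-3-methoxybenzaldehyde) | COc1cc(C=O)ccc1O | intermediate
6 | 5-bromovanillin (3-bromo-4-hydroxy-5-methoxybenzaldehyde) | COc1cc(C=O)cc(Br)c1O | intermediate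
7 | 5,6-dibromovanillin (2,3-dibromo-4-hydroxy-5-methoxybenzaldehyde) | COc1cc(C=O)c(Br)c(Br)c1O | intermediate
8 | 2,3,6-tribromo-4-hydroxy-5-methoxybenzaldehyde | COc1c(O)c(Br)c(Br)c(C=O)c1Br | intermediate
9 | 2,3,6-tribromo-4-hydroxy-5-methoxybenzyl alcohol (achiral) | COc1c(O)c(Br)c(Br)c(CO)c1Br | target

**Total step count:** 5. **Longest linear sequence:** 5 steps (1 + 2 → 3 → 5 → 7 → 8 → 9).

**Steps most likely to fail and fallbacks**

Step 4 (third bromination of a deactivated, fully flanked position; risk of stalling or of ipso-bromodeformylation). The fallback changes the order of events and sets out from 7. The aldehyde is reduced first (NaBH4, THF/H2O, 0 °C) to 2,3-dibromo-4-hydroxy-5-methoxybenzyl alcohol F1. Both hydroxyls are then acetylated (Ac2O, pyridine, DMAP cat., CH2Cl2) to give 4-(acetoxymethyl)-2,3-dibromo-6-methoxyphenyl acetate F2. This ring carries neither the deactivating formyl group nor the free para-phenol that opens the ipso pathway. Bromination of the single open position ortho to OMe (NBS, CF3CO2H, rt, dark) gives 4-(acetoxymethyl)-2,3,5-tribromo-6-methoxyphenyl acetate F3. Saponification of both esters (LiOH, THF/H2O, 0 °C, then pH 6) comes back to the route at the target 9.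

Step 1 (ortho/para selectivity, double addition, and isolation of a very water-soluble acid). The fallback replaces the phenolate addition by an aryllithium formylation and sets out from 1. Para-selective monobromination (Bu4NBr3, CH2Cl2/MeOH, rt) gives 4-bromo-2-methoxyphenol F4. Silylation (TBSCl, imidazole, DMF) gives (4-bromo-2-methoxyphenoxy)(tert-butyl)dimethylsilane F5. Bromine–lithium exchange (n-BuLi, THF, −78 °C) and a DMF quench give 4-[(tert-butyldimethylsilyl)oxy]-3-methoxybenzaldehyde F6. Desilylation (TBAF, THF, 0 °C) comes back to the route at vanillin 5, so steps 1 and 2 are both bypassed.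

Step 5 (hindered aldehyde that is deactivated as its phenoxide under borohydride; product is a quinone-methide-prone p-hydroxybenzyl alcohol). The fallback masks the phenol and uses a non-basic hydride, setting out from 8. Silylation (TBSCl, imidazole, DMF, rt) gives 2,3,6-tribromo-4-[(tert-butyldimethylsilyl)oxy]-5-methoxybenzaldehyde F7. Reduction with DIBAL-H (CH2Cl2, −78 °C, Rochelle salt work-up) gives {2,3,6-tribromo-4-[(tert-butyldimethylsilyl)oxy]-5-methoxyphenyl}methanol F8. Buffered desilylation (TBAF/AcOH, THF, 0 °C) comes back to the route at the target 9.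

**Further compounds**
F1 | step 4 | 2,3-dibromo-4-hydroxy-5-methoxybenzyl alcohol | COc1cc(CO)c(Br)c(Br)c1O
F2 | step 4 | 4-(acetoxymethyl)-2,3-dibromo-6-methoxyphenyl acetate | COc1cc(COC(C)=O)c(Br)c(Br)c1OC(C)=O
F3 | step 4 | 4-(acetoxymethyl)-2,3,5-tribromo-6-methoxyphenyl acetate | COc1c(OC(C)=O)c(Br)c(Br)c(COC(C)=O)c1Br
F4 | step 1 | 4-bromo-2-methoxyphenol | COc1cc(Br)ccc1O
F5 | step 1 | (4-bromo-2-methoxyphenoxy)(tert-butyl)dimethylsilane | COc1cc(Br)ccc1O[Si](C)(C)C(C)(C)C
F6 | step 1 | 4-[(tert-butyldimethylsilyl)oxy]-3-methoxybenzaldehyde | COc1cc(C=O)ccc1O[Si](C)(C)C(C)(C)C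
F7 | step 5 | 2,3,6-tribromo-4-[(tert-butyldimethylsilyl)oxy]-5-methoxybenzaldehyde | COc1c(O[Si](C)(C)C(C)(C)C)c(Br)c(Br)c(C=O)c1Br
F8 | step 5 | {2,3,6-tribromo-4-[(tert-butyldimethylsilyl)oxy]-5-methoxyphenyl}methanol | COc1c(O[Si](C)(C)C(C)(C)C)c(Br)c(Br)c(CO)c1Br
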